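**Assumptions (one line each)**
- Commercial phytol is the natural (2E,7R,11R) isomer, ≥95% E. Any Z isomer gives the 3-epimeric epoxide, which is removed by chromatography at compound 4.
- 4-Bromo-2,5-dimethylphenol is commercially available.

**Retrosynthesis**
1. β-Tocopherol (9) comes from chroman-4-ol 8 by hydrogenolysis of the O-benzyl ether and the benzylic C4–OH.
2. The pyran ring is formed last, by intramolecular Pd-catalysed C(aryl)–O coupling of a tertiary alcohol with an ortho aryl bromide. The C2–O bond is never broken, so C2 keeps its configuration.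
3. The C4a–C4 bond comes from addition of an aryl-cerium reagent (from 2) to chiral β-hydroxy aldehyde 6.
4. Phytol supplies C2 (phytol C3), the 4′R,8′R centres and the whole side chain. Sharpless epoxidation followed by Red-Al reduction gives the tertiary (R)-carbinol. The aromatic ring (from 4-bromo-2,5-dimethylphenol) is already present, and the pyran ring closes at step 6.

---

**Step 1**
Reactants: 1 (4-bromo-2,5-dimethylphenol)
Product: 2 (1-benzyloxy-4-bromo-2,5-dimethylbenzene)
Conditions: BnBr, K2CO3, DMF, rt
Reagents that add atoms: benzyl bromide, BrCc1ccccc1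
Why: Williamson O-benzylation masks the phenol so it survives LDA and Pd coupling and can be removed by hydrogenolysis at the end.

**Step 2**
Reactants: 3 ((2E,7R,11R)-phytol)
Product: 4 ((2R,3R,7R,11R)-2,3-epoxyphytol)
Conditions: Ti(OiPr)4 (10 mol%), D-(−)-diethyl tartrate (12 mol%), TBHP, 4 Å MS, CH2Cl2, −20 °C
Reagents that add atoms: tert-butyl hydroperoxide, CC(C)(C)OO (supplies the epoxide O)
Why: Sharpless asymmetric epoxidation of the E-allylic alcohol with the D-tartrate delivers O to one face, giving the 2R,3R trans-epoxide. Epoxide C3 becomes the future chroman C2, and the remote 7R,11R centres are untouched.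

**Step 3**
Reactants: 4
Product: 5 ((3R,7R,11R)-3,7,11,15-tetramethylhexadecane-1,3-diol)
Conditions: Red-Al, THF, 0 °C → rt
Reagents that add atoms: none
Why: Alkoxyaluminate-directed hydride delivery opens the 2,3-epoxy alcohol at C2. The C3–O bond is retained, so the tertiary (R)-carbinol is formed with its configuration fixed.

**Step 4**
Reactants: 5
Product: 6 ((3R,7R,11R)-3-hydroxy-3,7,11,15-tetramethylhexadecanal)
Conditions: TEMPO (10 mol%), PhI(OAc)2, CH2Cl2, rt
Reagents that add atoms: none
Why: TEMPO/BAIB oxidation is selective for the primary alcohol over the tertiary one. No stereocentre is touched, and the mild, near-neutral medium limits retro-aldol and dehydration.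

**Step 5**
Reactants: 2 and 6
Product: 7 ((3R,7R,11R)-1-[3-(benzyloxy)-6-bromo-2,5-dimethylphenyl]-3,7,11,15-tetramethylhexadecane-1,3-diol, C1 epimer mixture)
Conditions: 2 + LDA (3 equiv), THF, −78 °C, 1 h; then CeCl3 (3 equiv), −78 °C; then 6 (1 equiv), −78 → 0 °C; aq. NH4Cl
Reagents that add atoms: none
Why: LDA removes the only ring C–H made acidic by the ortho bromine. The resulting organocerium adds 1,2 to the aldehyde without enolising it, and excess reagent covers the free tertiary OH. The new benzylic stereocentre is unselective but is erased in step 7.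

**Step 6**
Reactants: 7
Product: 8 ((2R,4′R,8′R)-6-benzyloxy-2,5,8-trimethyl-2-(4,8,12-trimethyltridecyl)chroman-4-ol)
Conditions: Pd2(dba)3 (2.5 mol%), RockPhos (7 mol%), Cs2CO3, toluene, 100 °C
Reagents that add atoms: none
Why: Intramolecular Buchwald–Hartwig C–O coupling of the tertiary alkoxide with the aryl bromide closes the 6-membered ring. Only the Ar–Br bond is broken, so C2 is formed with retention.

**Step 7**
Reactants: 8
Product: 9 (β-tocopherol)
Conditions: H2 (1 atm), 10% Pd/C, EtOAc/EtOH, cat. AcOH, rt
Reagents that add atoms: none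
Why: Hydrogenolysis cleaves the O-benzyl ether to the free phenol and removes the electron-rich benzylic C4–OH as CH2. C2, C4′ and C8′ are not benzylic or epimerisable under these conditions.

---

**Compound list**

| No. | Name | SMILES | Role |
|---|---|---|---|
| 1 | 4-Bromo-2,5-dimethylphenol | Cc1cc(O)c(C)cc1Br | starting material |
| 2 | 1-Benzyloxy-4-bromo-2,5-dimethylbenzene | Cc1cc(OCc2ccccc2)c(C)cc1Br | intermediate |
| 3 | (2E,7R,11R)-Phytol | OC/C=C(\C)CCC[C@H](C)CCC[C@H](C)CCCC(C)C | starting material |
| 4 | (2R,3R,7R,11R)-2,3-Epoxyphytol | OC[C@H]1O[C@]1(C)CCC[C@H](C)CCC[C@H](C)CCCC(C)C | intermediate |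
| 5 | (3R,7R,11R)-3,7,11,15-Tetramethylhexadecane-1,3-diol | OCC[C@](C)(O)CCC[C@H](C)CCC[C@H](C)CCCC(C)C | intermediate |
| 6 | (3R,7R,11R)-3-Hydroxy-3,7,11,15-tetramethylhexadecanal | O=CC[C@](C)(O)CCC[C@H](C)CCC[C@H](C)CCCC(C)C | intermediate |
| 7 | Aryl diol adduct (C1 epimers) | Cc1cc(OCc2ccccc2)c(C)c(C(O)C[C@](C)(O)CCC[C@H](C)CCC[C@H](C)CCCC(C)C)c1Br | intermediate |
| 8 | (2R,4′R,8′R)-6-Benzyloxy-2,5,8-trimethyl-2-(4,8,12-trimethyltridecyl)chroman-4-ol | Cc1cc(OCc2ccccc2)c(C)c2c1O[C@](C)(CCC[C@H](C)CCC[C@H](C)CCCC(C)C)CC2O | intermediate |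
| 9 | (2R,4′R,8′R)-β-Tocopherol | Cc1cc(O)c(C)c2c1O[C@](C)(CCC[C@H](C)CCC[C@H](C)CCCC(C)C)CC2 | target |

**Totals:** 7 steps in total. The longest linear sequence is 6 steps (3 → 4 → 5 → 6 → 8 → 9, via 7).

**Three steps most likely to fail, each with a fallback that changes the approach**
1. **Step 6 (Pd-catalysed C–O coupling).** The aryl bromide is flanked by a methyl and a CH(OH) group, the nucleophile is a tertiary alkoxide, and the free benzylic OH may cause hydrodehalogenation. Fallback: condense 2,5-dimethylhydroquinone with phytol under ZnCl2 (Friedel–Crafts/cyclisation). This gives 2-ambo-β-tocopherol, and the 2R,4′R,8′R diastereomer is then isolated by preparative HPLC of the acetates.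
2. **Step 5 (ortho-lithiation and addition).** The lithiation regiochemistry may be imperfect, the aryllithium can eliminate LiBr to a benzyne, and the aldehyde is enolisable and carries a free OH. Fallback: convert diol 5 to its primary iodide and alkylate an arylcuprate made from 2 by SN2 coupling. This gives a CH2 link directly, so there is no benzylic alcohol.
3. **Step 4 (β-hydroxy aldehyde 6).** The aldehyde is prone to retro-aldol and dehydration to the enal. Fallback: make 6 from (6R,10R)-phytone (from phytol by ozonolysis) by catalytic enantioselective allylboration of the methyl ketone followed by ozonolysis. This avoids steps 2–4.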